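The runs come from a simulation for substances that don't exist; scatter was added.

Our ratio is the turnover yield, the target made per starting material consumed, which the elm run reads at 150 min as 40.7% over 81.7%, so 0.498; the oak run, at 85 °C, reads 0.491.

common to all: starting material 0.050 M
- elm: reagent 0.80 equiv; temperature 90 °C; the very flask that is asked about, followed so far
- oak: reagent 0.80 equiv; temperature 85 °C; run made earlier
- flask: reagent 0.800 equiv; temperature 90 °C; time 2.5 h

| run | time / min | target / % | starting material / % |
|---|---|---|---|
| elm | 12.0 | 11.1 | 36.9 |
| elm | 20.0 | 20.3 | 29.2 |
| elm | 30.0 | 25.8 | 23.6 |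
| elm | 40.0 | 31.3 | 22.0 |
| elm | 60.0 | 34.9 | 21.3 |
| elm | 90.0 | 37.4 | 19.6 |
| elm | 150 | 40.7 | 18.3 |
| oak | 12.0 | 7.2 | 41.1 |
| oak | 20.0 | 13.2 | 32.4 |
| oak | 30.0 | 19.0 | 27.9 |
| oak | 40.0 | 26.1 | 24.0 |
| oak | 60.0 | 31.5 | 21.8 |
| oak | 90.0 | 37.1 | 21.4 |
| oak | 150 | 39.5 | 19.5 |

(standard deviation of a reading: 1 percentage point)

- removed target is counted in
- additions bring no volume worth counting

- summer: at 2.5 h raise the temperature by 25 K, then wait 80 min
- noon: change nothing and wait 80 min more
- autumn: at 2.5 h add reagent, 100% of the amount charged, then wait 80 min
- winter: at 2.5 h take out 90% of the target then present, then wait 80 min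

1. target, in percent of the starting material first charged, at 2.5 h
2. the option that brings most further target ("none" if no option brings more than 2 percentage points) (summer / noon / autumn / winter / none)
3. target present, with what was taken out counted in, in percent of the starting material first charged, after noon
4. target present, with what was taken out counted in, in percent of the starting material first charged, after autumn

Elm is the flask asked about. We count one reagent per turnover, so its charge allows 80.0% of the starting material to turn over, and the 81.7% read matches that within scatter: reagent is the limiting reagent. From above, perfect turnovers would give 80.0% of target; from below, target was already 37.4% at 90.0 min and rising. Our ratio tightens the top, so we commit to 39.9%, with noon about the same. Heat and removal bring no reagent, so we count no new turnovers for them. Autumn brings enough reagent for the 18.3% of starting material left, and the elm run had consumed 78.0% of its starting material by 40.0 min, a shorter time than 80 min. So we reckon a gain of 9.1 percentage points, reaching 49.0%, below the ceiling of 49.8% set by turning over the whole charge.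

The forecast gives 40.5% (39.3% to 41.7%), 41.5% after noon (40% to 43.5%) and 49% after autumn (45% to 53%), and it chooses autumn. Its first figure stands above ours, and it names its risk: “Removing target would only help if the last step were reversible.”

The flask gives 39.5%, then 39.6% after noon and 49.0% after autumn, so the choice is autumn. Autumn gains 9.4 points, against 0.053 points for summer and 0.052 points for winter.

    starting material + reagent → intermediate (k = 0.0392 M⁻¹ s⁻¹, Ea = 57.0 kJ mol⁻¹)
    intermediate → target (k = 8.92 × 10⁻⁴ s⁻¹, Ea = 96.0 kJ mol⁻¹)
    starting material → decomposition product (k = 3.07 × 10⁻⁶ s⁻¹, Ea = 128 kJ mol⁻¹)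
    starting material + reagent → side product (k = 0.0400 M⁻¹ s⁻¹, Ea = 67.0 kJ mol⁻¹)
    (constants at 90 °C)

The forecast holds. At 150 min the flask holds 0.018% of its reagent and 19.3% of starting material, with side product 40.4% beside target 39.5%. Our ratio on that starting material gives 9.6 points, against the 9.4 points of autumn. For a neighbouring flask, the same but with 0.480 equiv of reagent, our ratio on that charge gives 23.9% of target. That neighbouring flask gives 23.7%, with 50.5% of starting material still there at 150 min.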